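The numbers come from no measurement; the result is computed.

I began from two times, the time the catalyst needs to clear the substrate and the time the side step needs to consume it, and asked which was the shorter.

in all of them: substrate 0.050 M; time 50 h
- Sunday's: free catalyst 0.10 mM
- Friday's: free catalyst 0.15 mM

    catalyst intermediate → free catalyst + target (k1 = 0.334 min⁻¹)
    substrate + free catalyst ⇌ catalyst intermediate (K2 = 340 M⁻¹, k2 = 102 M⁻¹ min⁻¹)
    substrate + target → side product (k3 = 0.00108 M⁻¹ min⁻¹)

- which of the two there is more of at the end, counted by the substrate in each, Sunday's (side product / target)
- which of the two there is more of at the end, counted by the substrate in each, Friday's (side product / target)
- amount of target at the end, in percent of the substrate charged, Sunday's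
- amount of target at the end, in percent of the substrate charged, Friday's

Let S be the charged substrate. With every catalyst unit releasing target at the release constant, the emptying time on Sunday's flask was 25.0 h, shorter than the 50 h allowed. With target at the full charge S, a substrate molecule's time by the side step was 309 h.

Then I turned the question round. For side product to hold more substrate than target, these two times would have had to stand close together, but the side time was far longer than the emptying time. Their ratio came to 0.0808 on Sunday's flask and 0.0539 on Friday's. I call this ratio the loss number λ, the emptying time over the side time.

The Michaelis constant K, the release constant plus the back constant, over the forward constant, was 6.22 mM, smaller than S, so I took the substrate as used up within the run. Integrating the side rate while target grew, and counting two substrate units per side product, I got a lost share L = λ(1/3 + K/S). That made 3.70% on Sunday's flask and 2.47% on Friday's.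

The forecast said target for Sunday's and target for Friday's, with 96.4% and 97.6% of target, where my reckoning gave 96.3% and 97.5%: “Target dominates both runs.”

The flasks gave target on Sunday's and target on Friday's, with 96.5% and 97.6% of target.

On Sunday's flask the catalyst cycle was still turning at 25.0 h, with 18.7% of the substrate left, 60.0% of the catalyst held as intermediate and side product at 2.95%. By 50.0 h substrate was down to 0.0251%, and side product read 3.51%. Scaling that reading by Friday's loss number, 0.0539 against 0.0808, gives 2.34%, and Friday's flask read 2.37%.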